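## Structural features

The target is a phenylcoumaran neolignan ester: a 2,3-dihydrobenzofuran whose benzo ring (ring A) carries OMe at C7 and a three-carbon chain at C5, whose C2 carries a 4-hydroxy-3-methoxyphenyl group (ring B) and whose C3 carries CH2OH. The terminal oxygen of the C5 chain is acylated by (E)-ferulic acid. C2 and C3 are the only stereocentres; they are adjacent, trans and (2R,3S). The O1–C2 bond is a benzylic aryl ether para to the ring B oxygen, so it can ionise under acid, open through a quinone methide under base once the ring B phenol is free, and be hydrogenolysed. The cinnamate (E-alkene, base-labile ester) rules out late hydrogenation and strong base. Two phenols and the C3 CH2OH stay free while only the propanol oxygen is acylated, so the two primary alcohols must be told apart. The real difficulty is absolute control of the C2/C3 pair: C3 is a C–H centre that must be set enantioselectively, and C2 is a benzylic C–O centre that must be set from C3 without scrambling. The key step uses the fact that O1 (on C7a of ring A) is bonded to C2 and that C2 is β to the exocyclic carbon on C3. With that carbon at the carboxyl level and tied to the C2 oxygen, C3 and C2 become C3 and C4 of an oxetan-2-one, whose strained benzylic C4–O bond lies five atoms from the ring A oxygen.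

## Logic of the disconnections

**25 ⇒ 24 ⇒ 20 + 23.** Bonds cut: the two O–Si bonds of 24, then the acyl C–O bond between the feruloyl carbonyl and the propanol oxygen. Reason: the cinnamate alkene and ester would not survive the hydrogenolysis and hydroxide steps the core needs, so the acyl group arrives last. Gain: the target falls into a ten-carbon acid and the chiral core 20. Demand: only the propanol oxygen of 20 may be acylated although a phenol is free. The C3 CH2OH is therefore carried as a silyl ether, and the ester is made by an alcohol-activating coupling in which the carboxylic acid is the only pronucleophile acidic enough to react. The last deprotection must be non-basic, because a ring B phenoxide can open O1–C2.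

**23 ⇒ 21.** Bond cut: the aryl O–Si bond. Reason: the phenol of the acid partner is masked so it cannot act as a second pronucleophile. Gain: 21 is purchased. Demand: the silyl ester formed alongside must be hydrolysed selectively.

**20 ⇒ 19 ⇒ 18 ⇒ 17.** Bonds cut: two benzyl C–O bonds, one O–Si bond, and the two C–H bonds that separate CH2OH from CO2H. Reason: the ring-forming step delivers the exocyclic carbon at the carboxyl level, and benzyl ethers carry the ring B and chain oxygens through it. Gain: 17 already holds every carbon and both stereocentres of the core. Demand: the reduction must not epimerise C3 (benzylic and α to the carboxyl), so an electrophilic, non-basic hydride is used. The hydrogenolysis must stop before the O1–C2 bond is touched.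

**17 ⇒ 15 (key disconnection).** Bond cut: O1–C2. Reason: this bond is the alkyl C–O bond of a β-lactone in 15, and it is strained, benzylic and para-oxygen-stabilised. Gain: the ring and C2 come from an open-chain relationship (anti) that aldol chemistry can set. Demand: alkyl–oxygen rather than acyl–oxygen cleavage, capture by oxygen faster than loss of a proton or CO2, and unmasking of the ring A oxygen without base or fluoride while the lactone is present. Three design choices follow:
- The ring A oxygen is carried as a 4-methoxybenzyl ether. It is stable to the hydroxide, hydroperoxide and palladium steps before, and is removed by the same Brønsted acid that activates the lactone.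
- A silyl ether was not chosen. It would be at risk in the hydroperoxide step, and its removal needs fluoride, which precipitates MgF2 from a magnesium Lewis acid in the same flask and, when basic, attacks the acyl carbon or eliminates.
- A Brønsted acid is used because the leaving group then stays an undissociated CO2H, which cannot shed CO2.

**15 ⇒ 13.** Bond cut: the lactone acyl C–O bond. Reason: closing the ring by carboxyl activation touches neither stereocentre, so anti becomes trans. Gain: an open-chain β-hydroxy acid. Demand: hydroxyl activation must be avoided (it would fragment), the base must be too weak to form a ketene from the α-aryl acyl derivative, and 15 must be kept cold and used at once.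

**13 ⇒ 11 ⇒ 8 + 9.** Bonds cut: the N-acyl bond to the auxiliary, then the Cα–Cβ bond (future C3–C2). Reason: an aldol addition makes this bond and both stereocentres in one step. Gain: two achiral aromatic pieces, one of them purchased (9). Demand: anti selectivity and absolute control, met by an oxazolidinone auxiliary in a MgCl2-catalysed anti-aldol reaction; the auxiliary must be removed without retro-aldol cleavage.

**8 ⇒ 6 ⇒ 5 ⇒ 4.** Bonds cut: the imide N–C(acyl) bond, the ester O–C bond, and the aryl–CH2 bond (future C3a–C3). Reason: the two-carbon acid unit is attached where a bromine can be placed regioselectively. Gain: a simple aryl bromide. Demand: a coupling that tolerates an ortho substituent and an electron-rich ring, and an ester that is cleaved by base because the PMB ether is acid-labile.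

**4 ⇒ 3 ⇒ 2 ⇒ 1.** Bonds cut: O–benzyl, O–PMB and C–Br. Reason: the free phenol of 1 directs bromine to its only free ortho position, and the acidity gap between phenol and alcohol lets the two oxygens be protected one after the other. Gain: 1 is purchased and already has the three-carbon chain. Demand: bromination ortho to OH rather than para to OMe, and phenol-selective alkylation with a weak base.

## Other disconnections considered

**Alternative 1:** The cut removes ring B and the exocyclic carbon on C3, leaving the benzofuran A2. In the forward sense an engineered myoglobin-type heme protein would transfer the carbene of N2CHCO2Et to C2=C3 of A2 on one face to give the exo cyclopropane A1. The oxygen-donor/ester-acceptor cyclopropane would then be opened at C2 by a ring B nucleophile to give A3.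
- In favour: the absolute configuration at C3 would come from a catalyst and not from an auxiliary. A2 is only a few steps from a ring A phenol. No strained lactone has to be handled. Opening of A1 at C2 with inversion, or through the oxocarbenium ion anti to the C3 substituent, would give the trans pair.
- Against: the carbene carbon ends as a CH2 that still carries the ester, so A3 has C3–CH2–CO2Et, one carbon more than the C3–CH2OH of the target. The ester carbon would have to be excised by a decarboxylative oxygenation, through radical chemistry next to a benzylic ether. The ring B nucleophile must be an aryl metal, since a Friedel–Crafts partner has two activated positions. An enzyme variant accepting a 7-methoxy-5-alkyl benzofuran would have to be found.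
- Comparison: both plans set C3 first and C2 from it, but the chosen plan builds the exocyclic carbon with the right count and oxidation level. In stereo-induction the catalytic enzyme step is the better of the two. In step economy the alternative is shorter as far as A1, and the one-carbon excision would probably cancel that lead.

**Alternative 2:** The cut is the aryl C7a–O1 bond. In the forward sense the hydroxy triflate A5 would be closed with Pd(OAc)2, 2-(di-tert-butylphosphino)-1,1'-binaphthyl and Cs2CO3 to A4, with retention at both centres because neither is a reaction site. A5 would come from a ketoreductase reduction with dynamic kinetic resolution of a 1,2-diaryl β-keto ester, followed by ester reduction and silylation.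
- In favour: one biocatalytic step would set both centres. No cation at C2 is involved. A4 is identical with 19 of the chosen route, so the acid reduction and silylation are not needed; on step economy the alternative is the better by two or three steps.
- Against: the triflate carbon is electron-rich and flanked by OMe and a branched side chain, so oxidative addition to zerovalent palladium would be slow. The secondary benzylic palladium alkoxide has a β-hydrogen and can collapse to a ketone and reduced arene. Carbonate can cleave the S–O bond of the triflate. The closure has no correcting element, so any syn/anti leakage of the enzyme would be carried into the product. An enzyme for so hindered a substrate has to be screened.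
- Comparison: the chosen plan forms the alkyl C–O bond by substitution at carbon without a transition metal, and both inversion and ionisation converge on the trans ring. The alternative forms the aryl C–O bond and depends on catalyst performance on a hindered substrate. On stereocontrol the alternative is at least the equal of the chosen plan; on robustness of the ring closure the chosen plan is judged safer.

**Alternative 3:** The cut is C3–C3a; the precursor is the (R)-flavanone A7, in which the ring A carbon is still bonded to the carbonyl carbon. In the forward sense PhI(OAc)2, H2SO4 and HC(OMe)3 would convert A7, through its enol ether and an α-iodanyl intermediate, into A6 by a 1,2-shift of the ring A carbon from C4 to C3.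
- In favour: A6 is the methyl ester counterpart of 17, so this route meets the chosen one at the same oxidation level. Flavanones are quickly assembled, and a catalytic asymmetric 1,4-arylation of a chromone could supply the enantiomer. The migration anti to the departing iodane should give the trans ester.
- Against: enantiopure flavanones racemise by reversible opening to the 2'-hydroxychalcone, which a strongly acidic medium invites. Migration of ring B (isoflavone formation) and dehydrogenation to the flavone compete, which is why ring B must be detuned as its acetate. A trivalent iodine oxidant and strong acid meet an electron-rich ring A and benzylic ethers.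
- Comparison: the ring and the carboxyl-level C3 are the same in both plans. In the alternative C3 is set from C2, and its absolute configuration rests on the stability of A7 under acidic oxidative conditions. In the chosen plan the anchor centre C3 is never a reaction site during ring closure. In step economy the alternative is probably the better by two or three steps, since no auxiliary is attached and removed.

Key step: step 10

## Remarks before the steps

- Abbreviations: ArA = 5-[3-(benzyloxy)propyl]-3-methoxy-2-[(4-methoxybenzyl)oxy]phenyl; ArB = 4-(benzyloxy)-3-methoxyphenyl; PMB = 4-methoxybenzyl; TBS = tert-butyldimethylsilyl.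
- Compounds 1, 9 and 21, both enantiomers of 4-benzyloxazolidin-2-one and BrZnCH2CO2Et (as a THF solution) are taken as purchased.
- Assumption: the facial sense of step 7 is that of the magnesium-chelated Z-enolate, with the aldehyde approaching anti to the benzyl group of the (S)-auxiliary.

## Steps

**Step 1**
Reactants: 1 3-(4-hydroxy-3-methoxyphenyl)propan-1-ol
Product: 2 2-bromo-4-(3-hydroxypropyl)-6-methoxyphenol
Conditions: NBS (1.0 equiv), i-Pr2NH (10 mol %), CH2Cl2, 0 °C
Reagents that add atoms: N-bromosuccinimide, O=C1CCC(=O)N1Br
Why: Electrophilic aromatic bromination of a phenol; the para position is blocked and amine-mediated delivery of bromine to the hydrogen-bonded phenol favours its one free ortho position over the site para to OMe; the primary alcohol is inert.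

**Step 2**
Reactants: 2 2-bromo-4-(3-hydroxypropyl)-6-methoxyphenol
Product: 3 3-{3-bromo-5-methoxy-4-[(4-methoxybenzyl)oxy]phenyl}propan-1-ol
Conditions: PMBCl, K2CO3, Bu4NI (cat.), DMF, 50 °C
Reagents that add atoms: 4-methoxybenzyl chloride, COc1ccc(CCl)cc1
Why: Williamson etherification; K2CO3 deprotonates only the phenol (made more acidic by the ortho bromine), so the aliphatic alcohol stays free.

**Step 3**
Reactants: 3 3-{3-bromo-5-methoxy-4-[(4-methoxybenzyl)oxy]phenyl}propan-1-ol
Product: 4 5-[3-(benzyloxy)propyl]-1-bromo-3-methoxy-2-[(4-methoxybenzyl)oxy]benzene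
Conditions: NaH, BnBr, Bu4NI (cat.), THF/DMF, 0 °C → rt
Reagents that add atoms: benzyl bromide, BrCc1ccccc1
Why: Williamson etherification of the only remaining hydroxyl; aryl bromide and PMB ether are stable to the alkoxide.

**Step 4**
Reactants: 4 5-[3-(benzyloxy)propyl]-1-bromo-3-methoxy-2-[(4-methoxybenzyl)oxy]benzene
Product: 5 ethyl 2-ArA-acetate
Conditions: BrZnCH2CO2Et (2 equiv), Pd2(dba)3 (2 mol %), XPhos (8 mol %), THF, 65 °C
Reagents that add atoms: (2-ethoxy-2-oxoethyl)zinc bromide, CCOC(=O)C[Zn]Br
Why: Negishi coupling of a Reformatsky reagent (α-arylation of a zinc ester enolate): oxidative addition of the aryl bromide to zerovalent palladium, transmetalation from zinc, reductive elimination; the zinc enolate is non-basic and does not self-condense, and the bulky biaryl phosphine copes with the ortho substituent.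

**Step 5**
Reactants: 5 ethyl 2-ArA-acetate
Product: 6 2-ArA-acetic acid
Conditions: LiOH, THF/MeOH/H2O, rt; then 1 M HCl to pH 3, 0 °C
Reagents that add atoms: lithium hydroxide, [Li+].[OH-]
Why: Ester saponification; an ethyl ester is used so that no acid is needed for its cleavage, and the cold, brief acidification spares the acid-labile aryl PMB ether.

**Step 6**
Reactants: 6 2-ArA-acetic acid
Product: 8 (S)-4-benzyl-3-(2-ArA-acetyl)oxazolidin-2-one, via mixed pivalic anhydride 7 (not isolated)
Conditions: PivCl, Et3N, THF, −20 °C; then (S)-4-benzyloxazolidin-2-one, LiCl, −20 °C → rt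
Reagents that add atoms: pivaloyl chloride, CC(C)(C)C(=O)Cl (kept only in 7); (S)-4-benzyl-1,3-oxazolidin-2-one, O=C1N[C@@H](Cc2ccccc2)CO1
Why: N-acylation of the auxiliary through a mixed anhydride; the hindered pivaloyl carbonyl directs the lithium-chloride-activated oxazolidinone to the arylacetyl carbonyl.

**Step 7**
Reactants: 8 (S)-4-benzyl-3-(2-ArA-acetyl)oxazolidin-2-one; 9 4-(benzyloxy)-3-methoxybenzaldehyde
Product: 11 (S)-4-benzyl-3-[(2R,3S)-2-ArA-3-ArB-3-hydroxypropanoyl]oxazolidin-2-one, via trimethylsilyl ether 10 (not isolated)
Conditions: MgCl2 (20 mol %), Et3N (2 equiv), TMSCl (1.5 equiv), EtOAc, 23 °C; then 10% aq. citric acid, THF, 0 °C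
Reagents that add atoms: chlorotrimethylsilane, C[Si](C)(C)Cl (kept only in 10)
Why: MgCl2-catalysed Evans anti-aldol reaction: soft enolisation gives the magnesium-chelated Z-enolate (easier here because the α-proton is benzylic), and the non-enolisable aldehyde adds through a closed boat-like transition state on the face opposite the auxiliary benzyl group, setting (2R) and, anti to it, (3S); silylation of the aldolate by TMSCl releases the magnesium and blocks retro-aldol, and the TMS ether is hydrolysed on mild acidic work-up.

**Step 8**
Reactants: 11 (S)-4-benzyl-3-[(2R,3S)-2-ArA-3-ArB-3-hydroxypropanoyl]oxazolidin-2-one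
Product: 13 (2R,3S)-2-ArA-3-ArB-3-hydroxypropanoic acid, via peroxy acid 12 (not isolated)
Conditions: LiOH, 30% H2O2, THF/H2O (3:1), 0 °C; then aq. Na2SO3; 1 M HCl to pH 3, 0 °C
Reagents that add atoms: hydrogen peroxide, OO
Why: Hydroperoxide cleavage of the N-acyl oxazolidinone: the hydroperoxide anion is more nucleophilic and less basic than hydroxide, attacks the exocyclic carbonyl and gives the peroxy acid, which sulfite reduces; low temperature and short contact limit retro-aldol cleavage and α-epimerisation, and the auxiliary is recovered.

**Step 9**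
Reactants: 13 (2R,3S)-2-ArA-3-ArB-3-hydroxypropanoic acid
Product: 15 (3R,4S)-3-ArA-4-ArB-oxetan-2-one (trans), via mixed sulfonic anhydride 14 (not isolated)
Conditions: PhSO2Cl (2 equiv), pyridine, −10 → 0 °C; cold work-up, used at once
Reagents that add atoms: benzenesulfonyl chloride, O=S(=O)(Cl)c1ccccc1 (kept only in 14)
Why: Carboxyl-activating β-lactonisation: the carboxylate is sulfonylated and the C3 hydroxyl attacks the activated carbonyl (4-exo-trig), so neither stereocentre is a reaction site and the anti acid gives the trans lactone; pyridine is too weak a base to form a ketene from the α-aryl acyl derivative, and the lactone is kept cold because its electron-rich C4 aryl group makes it prone to lose CO2.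

**Step 10 (key step)**
Reactants: 15 (3R,4S)-3-ArA-4-ArB-oxetan-2-one
Product: 17 (2R,3R)-2-ArB-5-[3-(benzyloxy)propyl]-7-methoxy-2,3-dihydrobenzofuran-3-carboxylic acid (trans), via phenol lactone 16 (not isolated)
Conditions: TFA (10 equiv), C6HMe5 (3 equiv), CH2Cl2, −20 → 0 °C
Reagents that add atoms: none
Why: TFA cleaves the aryl PMB ether (the PMB cation is taken up by pentamethylbenzene in a Friedel–Crafts alkylation) and protonates the lactone carbonyl; the C4–O bond, strained, benzylic and assisted by the para benzyloxy group of ring B, then lengthens and the ring A oxygen on C7a bonds to C4 from the side opposite the departing carboxyl oxygen. The closest known reaction type is the acid- or Lewis-acid-promoted alkyl–oxygen opening of β-lactones by oxygen nucleophiles with inversion (phenols intermolecularly, pendant ether or hydroxyl oxygens intramolecularly to give cyclic ether acids). The dihydrofuran ring closes in the 5-exo-tet mode, the breaking C–O bond lying outside the new ring. The new stereocentre C2 is controlled by the substrate: backside entry inverts lactone C4 (S) to C2 (R), and if the ion pair separates the same face is still taken because it places ring B trans to the C3 carboxyl, while C3 is not a reaction site and keeps its configuration. The step needs alkyl–oxygen rather than acyl–oxygen cleavage, which the cation-stabilising ring B and the poor nucleophilicity of a neutral phenol toward a carbonyl under acid secure. It also needs capture rather than fragmentation, which is secured because in TFA the leaving group remains an undissociated CO2H that cannot lose CO2 and because five-membered capture should outrun loss of the C3 proton. The benzyl ethers tolerate cold dilute TFA, and the reaction is quenched cold so that the kinetic trans acid is not exposed to acid longer than needed.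

**Step 11**
Reactants: 17 (2R,3R)-2-ArB-5-[3-(benzyloxy)propyl]-7-methoxy-2,3-dihydrobenzofuran-3-carboxylic acid
Product: 18 {(2R,3S)-2-ArB-5-[3-(benzyloxy)propyl]-7-methoxy-2,3-dihydrobenzofuran-3-yl}methanol
Conditions: BH3·THF (3 equiv), THF, 0 °C → rt; MeOH quench, aqueous work-up
Reagents that add atoms: none
Why: Borane reduction of a free carboxylic acid via the acyloxyborane; the reagent is electrophilic and non-basic, so the benzylic, carboxyl-activated C3–H is not epimerised and the ethers are untouched.

**Step 12**
Reactants: 18 {(2R,3S)-2-ArB-5-[3-(benzyloxy)propyl]-7-methoxy-2,3-dihydrobenzofuran-3-yl}methanol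
Product: 19 tert-butyl{[(2R,3S)-2-ArB-5-[3-(benzyloxy)propyl]-7-methoxy-2,3-dihydrobenzofuran-3-yl]methoxy}dimethylsilane
Conditions: TBSCl, imidazole, CH2Cl2, rt
Reagents that add atoms: tert-butyldimethylsilyl chloride, CC(C)(C)[Si](C)(C)Cl
Why: Silylation of the only free hydroxyl, so that it stays masked when the chain alcohol is released and acylated.

**Step 13**
Reactants: 19 tert-butyl{[(2R,3S)-2-ArB-5-[3-(benzyloxy)propyl]-7-methoxy-2,3-dihydrobenzofuran-3-yl]methoxy}dimethylsilane
Product: 20 4-[(2R,3S)-3-(tert-butyldimethylsilyloxymethyl)-5-(3-hydroxypropyl)-7-methoxy-2,3-dihydrobenzofuran-2-yl]-2-methoxyphenol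
Conditions: H2 (1 atm), 10% Pd/C, EtOAc, rt
Reagents that add atoms: none
Why: Catalytic hydrogenolysis of the aryl and the alkyl benzyl ether; EtOAc keeps the TBS ether intact, and the reaction is stopped once both benzyl groups are gone because the hindered, ring-bound benzylic O1–C2 bond is cleaved more slowly.

**Step 14**
Reactants: 21 (E)-ferulic acid
Product: 23 (E)-3-[4-(tert-butyldimethylsilyloxy)-3-methoxyphenyl]acrylic acid, via bis-silyl ferulate 22 (not isolated)
Conditions: TBSCl (2.5 equiv), imidazole, DMF, rt; then AcOH/THF/H2O, rt
Reagents that add atoms: tert-butyldimethylsilyl chloride, CC(C)(C)[Si](C)(C)Cl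
Why: Silylation of phenol and carboxyl, then hydrolysis of the silyl ester, which is far more labile than the aryl silyl ether.

**Step 15**
Reactants: 20 4-[(2R,3S)-3-(tert-butyldimethylsilyloxymethyl)-5-(3-hydroxypropyl)-7-methoxy-2,3-dihydrobenzofuran-2-yl]-2-methoxyphenol; 23 (E)-3-[4-(tert-butyldimethylsilyloxy)-3-methoxyphenyl]acrylic acid
Product: 24 3-[(2R,3S)-3-(tert-butyldimethylsilyloxymethyl)-2-(4-hydroxy-3-methoxyphenyl)-7-methoxy-2,3-dihydrobenzofuran-5-yl]propyl (E)-3-[4-(tert-butyldimethylsilyloxy)-3-methoxyphenyl]acrylate
Conditions: PPh3, DIAD, THF, 0 °C → rt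
Reagents that add atoms: none
Why: Mitsunobu esterification: only the aliphatic alcohol is turned into an alkoxyphosphonium ion and the carboxylic acid, far more acidic than the ring B phenol, is the pronucleophile, so the phenol is not acylated or alkylated; the medium is near neutral and the E-alkene is untouched.

**Step 16**
Reactants: 24 3-[(2R,3S)-3-(tert-butyldimethylsilyloxymethyl)-2-(4-hydroxy-3-methoxyphenyl)-7-methoxy-2,3-dihydrobenzofuran-5-yl]propyl (E)-3-[4-(tert-butyldimethylsilyloxy)-3-methoxyphenyl]acrylate
Product: 25 3-[(2R,3S)-2-(4-hydroxy-3-methoxyphenyl)-3-(hydroxymethyl)-7-methoxy-2,3-dihydrobenzofuran-5-yl]propyl (E)-3-(4-hydroxy-3-methoxyphenyl)acrylate (CNP0149450.1)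
Conditions: TBAF, AcOH (1:1), THF, 0 °C → rt
Reagents that add atoms: none
Why: Fluoride desilylation of the primary alkyl and the aryl TBS ether; buffering with acetic acid prevents phenoxide-triggered opening of O1–C2 and cleavage of the cinnamate ester.

## Compound list

1 | 3-(4-hydroxy-3-methoxyphenyl)propan-1-ol (dihydroconiferyl alcohol) | COc1cc(CCCO)ccc1O | starting material
2 | 2-bromo-4-(3-hydroxypropyl)-6-methoxyphenol | COc1cc(CCCO)cc(Br)c1O | intermediate
3 | 3-{3-bromo-5-methoxy-4-[(4-methoxybenzyl)oxy]phenyl}propan-1-ol | COc1ccc(COc2c(Br)cc(CCCO)cc2OC)cc1 | intermediate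
4 | 5-[3-(benzyloxy)propyl]-1-bromo-3-methoxy-2-[(4-methoxybenzyl)oxy]benzene | COc1ccc(COc2c(Br)cc(CCCOCc3ccccc3)cc2OC)cc1 | intermediate
5 | ethyl 2-ArA-acetate | CCOC(=O)Cc1cc(CCCOCc2ccccc2)cc(OC)c1OCc1ccc(OC)cc1 | intermediate
6 | 2-ArA-acetic acid | OC(=O)Cc1cc(CCCOCc2ccccc2)cc(OC)c1OCc1ccc(OC)cc1 | intermediate
7 | 2-ArA-acetic pivalic anhydride | CC(C)(C)C(=O)OC(=O)Cc1cc(CCCOCc2ccccc2)cc(OC)c1OCc1ccc(OC)cc1 | intermediate (not isolated)
8 | (S)-4-benzyl-3-(2-ArA-acetyl)oxazolidin-2-one | O=C1OC[C@H](Cc2ccccc2)N1C(=O)Cc1cc(CCCOCc2ccccc2)cc(OC)c1OCc1ccc(OC)cc1 | intermediate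
9 | 4-(benzyloxy)-3-methoxybenzaldehyde | COc1cc(C=O)ccc1OCc1ccccc1 | starting material
10 | (S)-4-benzyl-3-[(2R,3S)-2-ArA-3-ArB-3-(trimethylsilyloxy)propanoyl]oxazolidin-2-one | O=C1OC[C@H](Cc2ccccc2)N1C(=O)[C@H](c1cc(CCCOCc2ccccc2)cc(OC)c1OCc1ccc(OC)cc1)[C@H](O[Si](C)(C)C)c1ccc(OCc2ccccc2)c(OC)c1 | intermediate (not isolated)
11 | (S)-4-benzyl-3-[(2R,3S)-2-ArA-3-ArB-3-hydroxypropanoyl]oxazolidin-2-one | O=C1OC[C@H](Cc2ccccc2)N1C(=O)[C@H](c1cc(CCCOCc2ccccc2)cc(OC)c1OCc1ccc(OC)cc1)[C@H](O)c1ccc(OCc2ccccc2)c(OC)c1 | intermediate
12 | (2R,3S)-2-ArA-3-ArB-3-hydroxypropaneperoxoic acid | OOC(=O)[C@H](c1cc(CCCOCc2ccccc2)cc(OC)c1OCc1ccc(OC)cc1)[C@H](O)c1ccc(OCc2ccccc2)c(OC)c1 | intermediate (not isolated)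
13 | (2R,3S)-2-ArA-3-ArB-3-hydroxypropanoic acid | OC(=O)[C@H](c1cc(CCCOCc2ccccc2)cc(OC)c1OCc1ccc(OC)cc1)[C@H](O)c1ccc(OCc2ccccc2)c(OC)c1 | intermediate
14 | benzenesulfonic (2R,3S)-2-ArA-3-ArB-3-hydroxypropanoic anhydride | O=S(=O)(OC(=O)[C@H](c1cc(CCCOCc2ccccc2)cc(OC)c1OCc1ccc(OC)cc1)[C@H](O)c1ccc(OCc2ccccc2)c(OC)c1)c1ccccc1 | intermediate (not isolated)
15 | (3R,4S)-3-ArA-4-ArB-oxetan-2-one (trans) | c1ccccc1COCCCc1cc(OC)c(OCc2ccc(OC)cc2)c(c1)[C@H]1C(=O)O[C@@H]1c1ccc(OCc2ccccc2)c(OC)c1 | intermediate (key-step precursor)
16 | (3R,4S)-3-{5-[3-(benzyloxy)propyl]-2-hydroxy-3-methoxyphenyl}-4-ArB-oxetan-2-one | c1ccccc1COCCCc1cc(OC)c(O)c(c1)[C@H]1C(=O)O[C@@H]1c1ccc(OCc2ccccc2)c(OC)c1 | intermediate (not isolated)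
17 | (2R,3R)-2-ArB-5-[3-(benzyloxy)propyl]-7-methoxy-2,3-dihydrobenzofuran-3-carboxylic acid (trans) | c1ccccc1COCCCc1cc(OC)c2c(c1)[C@@H](C(=O)O)[C@H](c1ccc(OCc3ccccc3)c(OC)c1)O2 | intermediate (key-step product)
18 | {(2R,3S)-2-ArB-5-[3-(benzyloxy)propyl]-7-methoxy-2,3-dihydrobenzofuran-3-yl}methanol | c1ccccc1COCCCc1cc(OC)c2c(c1)[C@@H](CO)[C@H](c1ccc(OCc3ccccc3)c(OC)c1)O2 | intermediate
19 | TBS ether of 18 | c1ccccc1COCCCc1cc(OC)c2c(c1)[C@@H](CO[Si](C)(C)C(C)(C)C)[C@H](c1ccc(OCc3ccccc3)c(OC)c1)O2 | intermediate
20 | 4-[(2R,3S)-3-(tert-butyldimethylsilyloxymethyl)-5-(3-hydroxypropyl)-7-methoxy-2,3-dihydrobenzofuran-2-yl]-2-methoxyphenol | OCCCc1cc(OC)c2c(c1)[C@@H](CO[Si](C)(C)C(C)(C)C)[C@H](c1ccc(O)c(OC)c1)O2 | intermediate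
21 | (E)-ferulic acid | COc1cc(/C=C/C(=O)O)ccc1O | starting material
22 | tert-butyldimethylsilyl (E)-3-[4-(tert-butyldimethylsilyloxy)-3-methoxyphenyl]acrylate | COc1cc(/C=C/C(=O)O[Si](C)(C)C(C)(C)C)ccc1O[Si](C)(C)C(C)(C)C | intermediate (not isolated)
23 | (E)-3-[4-(tert-butyldimethylsilyloxy)-3-methoxyphenyl]acrylic acid | COc1cc(/C=C/C(=O)O)ccc1O[Si](C)(C)C(C)(C)C | intermediate
24 | bis-TBS ether of the target (C3 CH2O–TBS and ferulate ArO–TBS) | COc1cc(/C=C/C(=O)OCCCc2cc(OC)c3c(c2)[C@@H](CO[Si](C)(C)C(C)(C)C)[C@H](c2ccc(O)c(OC)c2)O3)ccc1O[Si](C)(C)C(C)(C)C | intermediate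
25 | 3-[(2R,3S)-2-(4-hydroxy-3-methoxyphenyl)-3-(hydroxymethyl)-7-methoxy-2,3-dihydrobenzofuran-5-yl]propyl (E)-ferulate | COc1cc(/C=C/C(=O)OCCCc2cc(OC)c3c(c2)[C@@H](CO)[C@H](c2ccc(O)c(OC)c2)O3)ccc1O | target

## Step count and least certain steps

Total: 16 steps. Longest linear sequence: 15 steps (1 → 25 through steps 1–13, 15 and 16); step 14 is a one-step side branch.

**Step 10 (key step).** Most likely failure: once the C4–O bond has ionised, loss of the C3 proton or fragmentation with loss of CO2 outruns capture by the ring A oxygen, or the freed phenol undergoes acyl transfer at the strained carbonyl. The cation is strongly stabilised, the C3–H is benzylic and carboxyl-activated, and all three pathways relieve the same ring strain. Fallback (sets out from 11, returns at 18): the carboxyl carbon is reduced before the ring is closed, so none of these pathways exists. LiBH4 (THF, 1 equiv MeOH, 0 °C) would remove the auxiliary reductively to give (1S,2S)-1-ArB-2-ArA-propane-1,3-diol F1. TFA and pentamethylbenzene in CH2Cl2 at 0 °C would then remove the PMB group and ionise the benzylic carbinol, and the ring A oxygen would close the ring anti to the CH2OH group. This acid-mediated cyclodehydration of an ortho-hydroxyaryl benzylic alcohol would give 18 directly.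

**Step 7.** Most likely failure: poor facial or anti selectivity, or slow addition to the electron-rich aldehyde with α-epimerisation of the α-aryl imide by Et3N; an arylacetyl enolate is more stabilised than the propionyl enolates for which this aldol is best known. Fallback (sets out from 6, returns at 17): the syn aldol is accepted and the carbinol centre is corrected in the ring closure.
- Acylation of (R)-4-benzyloxazolidin-2-one as in step 6 would give (R)-4-benzyl-3-(2-ArA-acetyl)oxazolidin-2-one F2.
- Its dibutylboron Z-enolate (Bu2BOTf, i-Pr2NEt, CH2Cl2, −78 → 0 °C) and 9 would give the syn adduct (R)-4-benzyl-3-[(2R,3R)-2-ArA-3-ArB-3-hydroxypropanoyl]oxazolidin-2-one F3, with the α-centre already R.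
- LiOH/H2O2 would give (2R,3R)-2-ArA-3-ArB-3-hydroxypropanoic acid F4, and PhSO2Cl/pyridine the cis lactone (3R,4R)-3-ArA-4-ArB-oxetan-2-one F5.
- Under the conditions of step 10, F5 would ionise at C4 and be captured by the ring A oxygen anti to the C3 carboxyl. Any cis ring formed first should equilibrate through reversible ionisation of O1–C2, so that 17 results.

**Step 8.** Most likely failure: retro-aldol cleavage of the lithium aldolate (the departing enolate is stabilised by the aryl group) or attack of hydroxide on the ring carbonyl of the hindered imide. Fallback (sets out from 11, returns at 13): the aldolate is blocked before the cleavage. TESCl and imidazole would give (S)-4-benzyl-3-[(2R,3S)-2-ArA-3-ArB-3-(triethylsilyloxy)propanoyl]oxazolidin-2-one F6. LiOH/H2O2 would then give (2R,3S)-2-ArA-3-ArB-3-(triethylsilyloxy)propanoic acid F7, and AcOH/THF/H2O would remove the silyl group to give 13.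

**Step 9.** Most likely failure: fragmentation of the lactone with loss of CO2 while it forms or is worked up, because the C4 aryl group is a strong donor. Fallback (sets out from 13, returns at 17): the lactone is not isolated. TFA and pentamethylbenzene (CH2Cl2, −20 → 0 °C) applied to 13 would remove the PMB group to give (2R,3S)-2-{5-[3-(benzyloxy)propyl]-2-hydroxy-3-methoxyphenyl}-3-ArB-3-hydroxypropanoic acid F8. Its benzylic carbinol would ionise under the same acid and be captured by the ring A oxygen anti to the protonated C3 carboxyl, giving 17.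

## Further compounds

F1 | step 10 | (1S,2S)-1-ArB-2-ArA-propane-1,3-diol | OC[C@H](c1cc(CCCOCc2ccccc2)cc(OC)c1OCc1ccc(OC)cc1)[C@H](O)c1ccc(OCc2ccccc2)c(OC)c1
F2 | step 7 | (R)-4-benzyl-3-(2-ArA-acetyl)oxazolidin-2-one | O=C1OC[C@@H](Cc2ccccc2)N1C(=O)Cc1cc(CCCOCc2ccccc2)cc(OC)c1OCc1ccc(OC)cc1
F3 | step 7 | (R)-4-benzyl-3-[(2R,3R)-2-ArA-3-ArB-3-hydroxypropanoyl]oxazolidin-2-one | O=C1OC[C@@H](Cc2ccccc2)N1C(=O)[C@H](c1cc(CCCOCc2ccccc2)cc(OC)c1OCc1ccc(OC)cc1)[C@@H](O)c1ccc(OCc2ccccc2)c(OC)c1
F4 | step 7 | (2R,3R)-2-ArA-3-ArB-3-hydroxypropanoic acid | OC(=O)[C@H](c1cc(CCCOCc2ccccc2)cc(OC)c1OCc1ccc(OC)cc1)[C@@H](O)c1ccc(OCc2ccccc2)c(OC)c1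
F5 | step 7 | (3R,4R)-3-ArA-4-ArB-oxetan-2-one (cis) | c1ccccc1COCCCc1cc(OC)c(OCc2ccc(OC)cc2)c(c1)[C@H]1C(=O)O[C@H]1c1ccc(OCc2ccccc2)c(OC)c1
F6 | step 8 | (S)-4-benzyl-3-[(2R,3S)-2-ArA-3-ArB-3-(triethylsilyloxy)propanoyl]oxazolidin-2-one | O=C1OC[C@H](Cc2ccccc2)N1C(=O)[C@H](c1cc(CCCOCc2ccccc2)cc(OC)c1OCc1ccc(OC)cc1)[C@H](O[Si](CC)(CC)CC)c1ccc(OCc2ccccc2)c(OC)c1
F7 | step 8 | (2R,3S)-2-ArA-3-ArB-3-(triethylsilyloxy)propanoic acid | OC(=O)[C@H](c1cc(CCCOCc2ccccc2)cc(OC)c1OCc1ccc(OC)cc1)[C@H](O[Si](CC)(CC)CC)c1ccc(OCc2ccccc2)c(OC)c1
F8 | step 9 | (2R,3S)-2-{5-[3-(benzyloxy)propyl]-2-hydroxy-3-methoxyphenyl}-3-ArB-3-hydroxypropanoic acid | OC(=O)[C@H](c1cc(CCCOCc2ccccc2)cc(OC)c1O)[C@H](O)c1ccc(OCc2ccccc2)c(OC)c1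
A1 | alternative 1 | ethyl exo-1a,6b-dihydro-1H-cyclopropa[b]benzofuran-1-carboxylate carrying the ring A methoxy and 3-(benzyloxy)propyl groups | CCOC(=O)[C@@H]1[C@H]2Oc3c(OC)cc(CCCOCc4ccccc4)cc3[C@@H]12
A2 | alternative 1 | 5-[3-(benzyloxy)propyl]-7-methoxybenzofuran | COc1cc(CCCOCc2ccccc2)cc2ccoc12
A3 | alternative 1 | ethyl 2-{(2R,3R)-2-ArB-5-[3-(benzyloxy)propyl]-7-methoxy-2,3-dihydrobenzofuran-3-yl}acetate (trans) | CCOC(=O)C[C@H]1[C@H](c2ccc(OCc3ccccc3)c(OC)c2)Oc2c(OC)cc(CCCOCc3ccccc3)cc21
A4 | alternative 2 | trans-(2R,3S)-2-ArB-3-(tert-butyldimethylsilyloxymethyl)-7-methoxy-5-[3-(benzyloxy)propyl]-2,3-dihydrobenzofuran | c1ccccc1COCCCc1cc(OC)c2c(c1)[C@@H](CO[Si](C)(C)C(C)(C)C)[C@H](c1ccc(OCc3ccccc3)c(OC)c1)O2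
A5 | alternative 2 | (1R,2S)-1-ArB-2-{5-[3-(benzyloxy)propyl]-3-methoxy-2-(trifluoromethylsulfonyloxy)phenyl}-3-(tert-butyldimethylsilyloxy)propan-1-ol | c1ccccc1COCCCc1cc(OC)c(OS(=O)(=O)C(F)(F)F)c(c1)[C@@H](CO[Si](C)(C)C(C)(C)C)[C@@H](O)c1ccc(OCc2ccccc2)c(OC)c1
A6 | alternative 3 | methyl (2R,3R)-2-(4-acetoxy-3-methoxyphenyl)-5-[3-(benzyloxy)propyl]-7-methoxy-2,3-dihydrobenzofuran-3-carboxylate (trans) | c1ccccc1COCCCc1cc(OC)c2c(c1)[C@@H](C(=O)OC)[C@H](c1ccc(OC(C)=O)c(OC)c1)O2
A7 | alternative 3 | (R)-2-(4-acetoxy-3-methoxyphenyl)-6-[3-(benzyloxy)propyl]-8-methoxychroman-4-one | c1ccccc1COCCCc1cc(OC)c2c(c1)C(=O)C[C@H](c1ccc(OC(C)=O)c(OC)c1)O2
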